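**Retrosynthetic overview**

1. The strategy rests on the flavanone half: a 5,7-dioxygenated benzene ring A (C4a, C5, C6, C7, C8, C8a) fused through C4a–C8a to a 2-aryl-2,3-dihydro-4-pyranone (O1, C2, C3, C4). That heterocycle is what an aldehyde hetero-Diels–Alder reaction delivers, so the pyranone is made first with C2 (S) and ring A is annulated onto it last.
2. Last skeletal disconnection: ring A at C4a–C5 and C8–C8a, a [4+2] benzannulation of the (S)-5-bromo-2-aryl-2,3-dihydro-4H-pyran-4-one with 1,1-dimethoxy-3-trimethylsilyloxybutadiene, with HBr and MeOH leaving. Hydrogenolysis of five benzyl ethers and BCl3 cleavage of the chelated 5-OMe follow.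
3. The dihydropyranone comes from a catalytic asymmetric hetero-Diels–Alder reaction of the biaryl aldehyde with 1-methoxy-3-trimethylsilyloxybutadiene, then bromination at C5.
4. The biaryl bond (ring B C5' to apigenin C6) comes from Suzuki coupling of 6-iodo-tri-O-benzylapigenin (from apigenin) with a ring B pinacol boronate (from 5-iodovanillin).
5. Ring order: the flavone rings arrive with apigenin; the pyranone ring of the flavanone closes in step 8 and ring A in step 12.

Key step: step 12

Remark: the biaryl axis has three ortho substituents and is taken as not configurationally stable (the target carries no axial descriptor); slowly interconverting rotamers of the benzylated intermediates should converge on deprotection.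
Remark: the (S)-ligand in step 8 is assigned by analogy with binaphthol–titanium carbonyl additions, where the (S)-ligand directs attack to the Si face; the configuration of 12 is to be confirmed, and the (R)-ligand is used if the sense proves opposite.
Abbreviation: Ar = 3,4-bis(benzyloxy)-5-{5,7-bis(benzyloxy)-2-[4-(benzyloxy)phenyl]-4-oxo-4H-chromen-6-yl}phenyl.

**Route**

Step 1
Reactants: 1 apigenin
Product: 2 7-(benzyloxy)-2-[4-(benzyloxy)phenyl]-5-hydroxy-4H-chromen-4-one
Conditions: BnBr (2.2 equiv), K2CO3, DMF, rt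
Reagents that add atoms: benzyl bromide, BrCc1ccccc1
Why: Williamson etherification alkylates the 7- and 4'-hydroxyls, while the 5-hydroxyl, hydrogen-bonded to the C4 carbonyl, should stay free under mild carbonate conditions.

Step 2
Reactants: 2 7-(benzyloxy)-2-[4-(benzyloxy)phenyl]-5-hydroxy-4H-chromen-4-one
Product: 3 7-(benzyloxy)-2-[4-(benzyloxy)phenyl]-5-hydroxy-6-iodo-4H-chromen-4-one
Conditions: BnMe3N+ ICl2− (1.1 equiv), CaCO3, CH2Cl2/MeOH, rt
Reagents that add atoms: benzyltrimethylammonium dichloroiodate, C[N+](C)(C)Cc1ccccc1.Cl[I-]Cl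
Why: Electrophilic aromatic iodination with an ammonium dichloroiodate goes to C6 of 5-hydroxy-7-alkoxyflavones, ortho to the free chelated hydroxyl, with CaCO3 taking up the HCl.

Step 3
Reactants: 3 7-(benzyloxy)-2-[4-(benzyloxy)phenyl]-5-hydroxy-6-iodo-4H-chromen-4-one
Product: 4 5,7-bis(benzyloxy)-2-[4-(benzyloxy)phenyl]-6-iodo-4H-chromen-4-one
Conditions: BnBr, K2CO3, nBu4NI (cat.), DMF, 70 °C
Reagents that add atoms: benzyl bromide, BrCc1ccccc1
Why: Williamson etherification under more forcing conditions caps the hindered chelated phenol, so that it can neither bind titanium in step 8 nor activate its ring towards bromination in step 9.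

Step 4
Reactants: 5 5-iodovanillin
Product: 6 3,4-dihydroxy-5-iodobenzaldehyde
Conditions: AlCl3, pyridine, CH2Cl2, reflux; aq. HCl
Reagents that add atoms: none
Why: Hydroxyl-assisted demethylation of a guaiacol, in which aluminium bound to the phenoxide activates the neighbouring methyl ether and pyridine takes the methyl group, should leave the aryl iodide and the aldehyde untouched.

Step 5
Reactants: 6 3,4-dihydroxy-5-iodobenzaldehyde
Product: 7 3,4-bis(benzyloxy)-5-iodobenzaldehyde
Conditions: BnBr (2.4 equiv), K2CO3, DMF, 50 °C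
Reagents that add atoms: benzyl bromide, BrCc1ccccc1
Why: Williamson etherification of both catechol hydroxyls gives ethers that are removed with the others by hydrogenolysis at the end.

Step 6
Reactants: 7 3,4-bis(benzyloxy)-5-iodobenzaldehyde
Product: 8 3,4-bis(benzyloxy)-5-(4,4,5,5-tetramethyl-1,3,2-dioxaborolan-2-yl)benzaldehyde
Conditions: B2pin2, PdCl2(dppf) (5 mol%), KOAc, 1,4-dioxane, 85 °C
Reagents that add atoms: bis(pinacolato)diboron, CC1(C)OB(OC1(C)C)B1OC(C)(C)C(C)(C)O1
Why: Miyaura borylation of the aryl iodide tolerates the aldehyde under the weak acetate base and puts boron on the less hindered coupling partner.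

Step 7
Reactants: 4 5,7-bis(benzyloxy)-2-[4-(benzyloxy)phenyl]-6-iodo-4H-chromen-4-one; 8 3,4-bis(benzyloxy)-5-(4,4,5,5-tetramethyl-1,3,2-dioxaborolan-2-yl)benzaldehyde
Product: 9 Ar–CHO (3,4-bis(benzyloxy)-5-{5,7-bis(benzyloxy)-2-[4-(benzyloxy)phenyl]-4-oxo-4H-chromen-6-yl}benzaldehyde)
Conditions: Pd(OAc)2 (5 mol%), SPhos (10 mol%), K3PO4, toluene/H2O, 90 °C
Reagents that add atoms: none
Why: Suzuki–Miyaura coupling with a bulky electron-rich biarylphosphine should join the doubly ortho-substituted iodide to the ortho-alkoxy boronate, as this ligand class is used for tri-ortho-substituted biaryls.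

Step 8
Reactants: 9 Ar–CHO; 10 (E)-1-methoxy-3-(trimethylsilyloxy)buta-1,3-diene
Product: 12 (S)-2-Ar-2,3-dihydro-4H-pyran-4-one, via silylated aldol adduct 11 (not isolated)
Conditions: Ti(OiPr)4 (30 mol%), (S)-H8-BINOL (33 mol%), 4 Å MS, toluene, 0 °C; then TFA, CH2Cl2, 0 °C
Reagents that add atoms: none
Why: Catalytic asymmetric hetero-Diels–Alder reaction (Mukaiyama aldol addition under a binaphthol–titanium catalyst, then acid-promoted cyclisation with loss of methanol), in which the chiral titanium binaphtholate bound to the aldehyde is expected to shield the Re face so that the diene terminus adds to the Si face and C2 forms as (S); the loading is raised because the flavone carbonyl may hold part of the titanium.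

Step 9
Reactants: 12 (S)-2-Ar-2,3-dihydro-4H-pyran-4-one
Product: 13 (S)-5-bromo-2-Ar-2,3-dihydro-4H-pyran-4-one
Conditions: NBS (1.05 equiv), CH2Cl2, −40 → 0 °C, dark
Reagents that add atoms: N-bromosuccinimide, O=C1CCC(=O)N1Br
Why: Electrophilic α-bromination of the vinylogous ester (bromine transfer to the enol ether carbon C5, then loss of the C5 proton) should be selective because this push–pull alkene is the most nucleophilic site and one equivalent of NBS in CH2Cl2 without acid at low temperature is slow towards alkoxyarenes.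

Step 10
Reactants: 14 1,1-dimethoxyethene
Product: 15 4,4-dimethoxybut-3-en-2-one
Conditions: AcCl (1 equiv), 14 (2.1 equiv), Et2O, 0 °C → rt
Reagents that add atoms: acetyl chloride, CC(Cl)=O
Why: C-acylation of a ketene acetal by an acid chloride gives the acyl ketene acetal, with the second equivalent of 14 scavenging HCl as methyl acetate and chloromethane.

Step 11
Reactants: 15 4,4-dimethoxybut-3-en-2-one
Product: 16 1,1-dimethoxy-3-(trimethylsilyloxy)buta-1,3-diene
Conditions: TMSCl, Et3N, ZnCl2 (cat.), benzene, 40 °C; distillation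
Reagents that add atoms: chlorotrimethylsilane, C[Si](C)(C)Cl
Why: Soft enolisation and O-silylation of the methyl ketone, the conditions used for 1-methoxy-3-silyloxybutadiene, should give the cross-conjugated silyl dienol ether.

Step 12
Reactants: 13 (S)-5-bromo-2-Ar-2,3-dihydro-4H-pyran-4-one; 16 1,1-dimethoxy-3-(trimethylsilyloxy)buta-1,3-diene
Product: 19 (2S)-2-Ar-7-hydroxy-5-methoxychroman-4-one, via bromo cycloadduct 17 (not isolated), via aryl trimethylsilyl ether 18 (not isolated)
Conditions: 16 (3 equiv), TMSOTf (2.2 equiv), CH2Cl2, −78 → −20 °C; Et3N, −20 °C → rt; then 1 M HCl, THF, 0 °C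
Reagents that add atoms: none
Why: Proposed new method: TMSOTf silylates the C4 carbonyl of 13 to a 5-bromo-4-silyloxy-dihydropyrylium ion, the CH2 terminus of 16 adds to its C6 (the future C8a), and the bromine-bearing silyl enol ether carbon C5 (the future C4a) then captures the tethered dimethoxycarbenium carbon, so that ring A closes as a six-membered carbocycle by a Lewis acid promoted [4+2] addition across C5=C6 that may be concerted or run as conjugate addition followed by 6-endo ring closure, giving 17. The closest known reactions are the cycloaddition–aromatisation of 1,1-dialkoxy-3-silyloxybutadienes with 2-bromo-1,4-quinones and the Mukaiyama–Michael addition of silyl enol ethers to 2,3-dihydro-4H-pyran-4-ones and 4-silyloxybenzopyrylium salts; a 5-bromo-dihydropyranone has not been shown as the two-carbon partner, and as a push–pull alkene it is expected to need the silyl activation. In 17 the allylic ketal ionises under TMSOTf and loses the C8 proton to give a 5-methoxy-7-silyloxycyclohexadiene, and Et3N then removes HBr across C4a–C8a (the C8a hydrogen is now allylic and the loss is driven by aromatisation) to give aryl silyl ether 18, which dilute acid cleaves to the 7-phenol. The step needs one regiochemistry, acetal carbon on C4a and CH2 on C8a, and polarity secures it: the diene has a single nucleophilic terminus and the activated vinylogous ester a single electrophilic carbon, so OMe ends at C5 and OH at C7. No stereocentre that persists is formed (both ring-fusion centres of 17 become sp2) and C2, set in step 8, is a spectator; strong base is avoided so that the ring oxygen is not expelled from C8a before aromatisation. A second equivalent of TMSOTf is supplied because the flavone carbonyl is expected to hold one.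

Step 13
Reactants: 19 (2S)-2-Ar-7-hydroxy-5-methoxychroman-4-one
Product: 20 (2S)-2-{3,4-dihydroxy-5-[5,7-dihydroxy-2-(4-hydroxyphenyl)-4-oxo-4H-chromen-6-yl]phenyl}-7-hydroxy-5-methoxychroman-4-one
Conditions: H2 (1 atm), palladium on carbon (10 wt% Pd/C), THF/MeOH, rt
Reagents that add atoms: none
Why: Heterogeneous hydrogenolysis of the five aryl benzyl ethers under neutral conditions should be faster than reduction of the flavone C2=C3 bond, the two ketones or the cyclic benzylic C2–O bond, so the reaction is stopped after five equivalents of hydrogen.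

Step 14
Reactants: 20 (2S)-2-{3,4-dihydroxy-5-[5,7-dihydroxy-2-(4-hydroxyphenyl)-4-oxo-4H-chromen-6-yl]phenyl}-7-hydroxy-5-methoxychroman-4-one
Product: 21 (2S)-2-{3,4-dihydroxy-5-[5,7-dihydroxy-2-(4-hydroxyphenyl)-4-oxo-4H-chromen-6-yl]phenyl}-5,7-dihydroxychroman-4-one (target)
Conditions: BCl3 (1 M in CH2Cl2, excess), CH2Cl2, −20 → 0 °C; MeOH/H2O quench, acidic reversed-phase purification
Reagents that add atoms: none
Why: Chelation-directed ether cleavage, in which boron bridges the C4 carbonyl and the peri 5-OMe and chloride removes the methyl group, is selective for this one ether and is run without base, so that C2 (benzylic, para to a free phenol) is not epimerised through the chalcone.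

**Compound list**

1 | apigenin | O=c1cc(-c2ccc(O)cc2)oc2cc(O)cc(O)c12 | starting material
2 | 7-(benzyloxy)-2-[4-(benzyloxy)phenyl]-5-hydroxy-4H-chromen-4-one | O=c1cc(-c2ccc(OCc3ccccc3)cc2)oc2cc(OCc3ccccc3)cc(O)c12 | intermediate
3 | 7-(benzyloxy)-2-[4-(benzyloxy)phenyl]-5-hydroxy-6-iodo-4H-chromen-4-one | O=c1cc(-c2ccc(OCc3ccccc3)cc2)oc2cc(OCc3ccccc3)c(I)c(O)c12 | intermediate
4 | 5,7-bis(benzyloxy)-2-[4-(benzyloxy)phenyl]-6-iodo-4H-chromen-4-one | O=c1cc(-c2ccc(OCc3ccccc3)cc2)oc2cc(OCc3ccccc3)c(I)c(OCc3ccccc3)c12 | intermediate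
5 | 5-iodovanillin | COc1cc(C=O)cc(I)c1O | starting material
6 | 3,4-dihydroxy-5-iodobenzaldehyde | O=Cc1cc(O)c(O)c(I)c1 | intermediate
7 | 3,4-bis(benzyloxy)-5-iodobenzaldehyde | O=Cc1cc(OCc2ccccc2)c(OCc2ccccc2)c(I)c1 | intermediate
8 | 3,4-bis(benzyloxy)-5-(4,4,5,5-tetramethyl-1,3,2-dioxaborolan-2-yl)benzaldehyde | O=Cc1cc(OCc2ccccc2)c(OCc2ccccc2)c(B2OC(C)(C)C(C)(C)O2)c1 | intermediate
9 | Ar–CHO, 3,4-bis(benzyloxy)-5-{5,7-bis(benzyloxy)-2-[4-(benzyloxy)phenyl]-4-oxo-4H-chromen-6-yl}benzaldehyde | O=Cc4cc(OCc9ccccc9)c(OCc9ccccc9)c(-c1c(OCc9ccccc9)cc2oc(-c3ccc(OCc9ccccc9)cc3)cc(=O)c2c1OCc9ccccc9)c4 | intermediate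
10 | (E)-1-methoxy-3-(trimethylsilyloxy)buta-1,3-diene | CO/C=C/C(=C)O[Si](C)(C)C | starting material
11 | (S,E)-5-Ar-1-methoxy-5-(trimethylsilyloxy)pent-1-en-3-one (silylated aldol adduct) | CO/C=C/C(=O)C[C@@H](c4cc(OCc9ccccc9)c(OCc9ccccc9)c(-c1c(OCc9ccccc9)cc2oc(-c3ccc(OCc9ccccc9)cc3)cc(=O)c2c1OCc9ccccc9)c4)O[Si](C)(C)C | intermediate
12 | (S)-2-Ar-2,3-dihydro-4H-pyran-4-one | O=C5C[C@@H](c4cc(OCc9ccccc9)c(OCc9ccccc9)c(-c1c(OCc9ccccc9)cc2oc(-c3ccc(OCc9ccccc9)cc3)cc(=O)c2c1OCc9ccccc9)c4)OC=C5 | intermediate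
13 | (S)-5-bromo-2-Ar-2,3-dihydro-4H-pyran-4-one | O=C5C[C@@H](c4cc(OCc9ccccc9)c(OCc9ccccc9)c(-c1c(OCc9ccccc9)cc2oc(-c3ccc(OCc9ccccc9)cc3)cc(=O)c2c1OCc9ccccc9)c4)OC=C5Br | intermediate
14 | 1,1-dimethoxyethene | C=C(OC)OC | starting material
15 | 4,4-dimethoxybut-3-en-2-one | CC(=O)C=C(OC)OC | intermediate
16 | 1,1-dimethoxy-3-(trimethylsilyloxy)buta-1,3-diene | C=C(O[Si](C)(C)C)C=C(OC)OC | intermediate
17 | (2S)-2-Ar-4a-bromo-5,5-dimethoxy-7-(trimethylsilyloxy)-2,3,4a,5,8,8a-hexahydro-4H-chromen-4-one (ring-fusion centres transient, cis expected, not specified) | O=C5C[C@@H](c4cc(OCc9ccccc9)c(OCc9ccccc9)c(-c1c(OCc9ccccc9)cc2oc(-c3ccc(OCc9ccccc9)cc3)cc(=O)c2c1OCc9ccccc9)c4)OC6CC(O[Si](C)(C)C)=CC(OC)(OC)C56Br | intermediate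
18 | (2S)-2-Ar-5-methoxy-7-(trimethylsilyloxy)chroman-4-one | O=C5C[C@@H](c4cc(OCc9ccccc9)c(OCc9ccccc9)c(-c1c(OCc9ccccc9)cc2oc(-c3ccc(OCc9ccccc9)cc3)cc(=O)c2c1OCc9ccccc9)c4)Oc6cc(O[Si](C)(C)C)cc(OC)c65 | intermediate
19 | (2S)-2-Ar-7-hydroxy-5-methoxychroman-4-one | O=C5C[C@@H](c4cc(OCc9ccccc9)c(OCc9ccccc9)c(-c1c(OCc9ccccc9)cc2oc(-c3ccc(OCc9ccccc9)cc3)cc(=O)c2c1OCc9ccccc9)c4)Oc6cc(O)cc(OC)c65 | intermediate
20 | (2S)-2-{3,4-dihydroxy-5-[5,7-dihydroxy-2-(4-hydroxyphenyl)-4-oxo-4H-chromen-6-yl]phenyl}-7-hydroxy-5-methoxychroman-4-one | O=C1C[C@@H](c2cc(O)c(O)c(-c3c(O)cc4oc(-c5ccc(O)cc5)cc(=O)c4c3O)c2)Oc2cc(O)cc(OC)c21 | intermediate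
21 | (2S)-2-{3,4-dihydroxy-5-[5,7-dihydroxy-2-(4-hydroxyphenyl)-4-oxo-4H-chromen-6-yl]phenyl}-5,7-dihydroxychroman-4-one | O=C1C[C@@H](c2cc(O)c(O)c(-c3c(O)cc4oc(-c5ccc(O)cc5)cc(=O)c4c3O)c2)Oc2cc(O)cc(O)c21 | target

**Step count**

Total: 14 steps. Longest linear sequence: 9 steps (steps 4, 5, 6, 7, 8, 9, 12, 13, 14 from 5-iodovanillin; equally steps 1, 2, 3, 7, 8, 9, 12, 13, 14 from apigenin).

**Steps most likely to fail**

Step 12 (the proposed new method). The annulation may stop after the first C–C bond (conjugate addition without ring closure at the hindered bromo-substituted carbon), the push–pull alkene may not react at all, or the ring oxygen may be expelled from C8a before aromatisation. The fallback uses known chemistry and builds the flavanone by the chalcone route. It sets out from aldehyde 9 and comes back to the route at target 21.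
- 2',4',6'-Trihydroxyacetophenone is dibenzylated (BnBr, K2CO3, acetone, reflux) to 1-[2-hydroxy-4,6-bis(benzyloxy)phenyl]ethanone F1.
- Claisen–Schmidt condensation of F1 with 9 (KOH, EtOH/THF, rt) should give the 2'-hydroxychalcone F2.
- NaOAc in refluxing EtOH closes F2 by oxa-Michael addition to the racemic 5,7-di-O-benzylflavanone F3.
- Preparative HPLC on a polysaccharide chiral stationary phase separates the (2S)-5,7-di-O-benzylflavanone F4; the (2R)-isomer is re-equilibrated through F2 with base and recycled.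
- Hydrogenolysis of F4 under the conditions of step 13 removes all seven benzyl ethers and gives 21 directly, so step 14 is not needed.

Step 8. The titanium catalyst may be sequestered by the flavone carbonyl and its peri ether oxygen, which would give low conversion or eroded facial selectivity. The fallback sets the stereocentre before the flavone is attached. It sets out from boronate aldehyde 8 (with iodide 4) and comes back at 12.
- The same titanium–(S)-H8-BINOL conditions applied to 8, an ordinary substituted benzaldehyde, should give, via the silylated aldol adduct F5 and TFA cyclisation, the (S)-dihydropyranone boronate F6.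
- Suzuki coupling of F6 with 4 (Pd(OAc)2, SPhos, K3PO4, toluene/H2O, 70 °C, short reaction time to spare the vinylogous ester) then gives 12.

Step 9. Electrophilic bromination may also occur on the alkoxy-substituted flavone ring (C8 of the apigenin unit) or on ring B, giving over-brominated material. The fallback uses iodine, which is too weak an electrophile to substitute alkoxyarenes. It sets out from 12 and comes back at 19.
- I2 with pyridine in CH2Cl2 (0 °C → rt), the α-iodination used for enones and glycal-derived pyranones, should give the (S)-5-iodo-dihydropyranone F7.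
- F7 is taken through the conditions of step 12 in place of 13, with iodide as the leaving group, and should pass through the iodo cycloadduct F8 and silyl ether 18 to 19.

**Further compounds**

F1 | step 12 | 1-[2-hydroxy-4,6-bis(benzyloxy)phenyl]ethanone | CC(=O)c1c(O)cc(OCc9ccccc9)cc1OCc9ccccc9
F2 | step 12 | (E)-1-[2-hydroxy-4,6-bis(benzyloxy)phenyl]-3-Ar-prop-2-en-1-one | O=C(/C=C/c4cc(OCc9ccccc9)c(OCc9ccccc9)c(-c1c(OCc9ccccc9)cc2oc(-c3ccc(OCc9ccccc9)cc3)cc(=O)c2c1OCc9ccccc9)c4)c5c(O)cc(OCc9ccccc9)cc5OCc9ccccc9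
F3 | step 12 | racemic 2-Ar-5,7-bis(benzyloxy)chroman-4-one | O=C5CC(c4cc(OCc9ccccc9)c(OCc9ccccc9)c(-c1c(OCc9ccccc9)cc2oc(-c3ccc(OCc9ccccc9)cc3)cc(=O)c2c1OCc9ccccc9)c4)Oc6cc(OCc9ccccc9)cc(OCc9ccccc9)c65
F4 | step 12 | (2S)-2-Ar-5,7-bis(benzyloxy)chroman-4-one | O=C5C[C@@H](c4cc(OCc9ccccc9)c(OCc9ccccc9)c(-c1c(OCc9ccccc9)cc2oc(-c3ccc(OCc9ccccc9)cc3)cc(=O)c2c1OCc9ccccc9)c4)Oc6cc(OCc9ccccc9)cc(OCc9ccccc9)c65
F5 | step 8 | (S,E)-5-[3,4-bis(benzyloxy)-5-(4,4,5,5-tetramethyl-1,3,2-dioxaborolan-2-yl)phenyl]-1-methoxy-5-(trimethylsilyloxy)pent-1-en-3-one | CO/C=C/C(=O)C[C@@H](c1cc(OCc9ccccc9)c(OCc9ccccc9)c(B2OC(C)(C)C(C)(C)O2)c1)O[Si](C)(C)C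
F6 | step 8 | (S)-2-[3,4-bis(benzyloxy)-5-(4,4,5,5-tetramethyl-1,3,2-dioxaborolan-2-yl)phenyl]-2,3-dihydro-4H-pyran-4-one | O=C1C[C@@H](c2cc(OCc9ccccc9)c(OCc9ccccc9)c(B3OC(C)(C)C(C)(C)O3)c2)OC=C1
F7 | step 9 | (S)-5-iodo-2-Ar-2,3-dihydro-4H-pyran-4-one | O=C5C[C@@H](c4cc(OCc9ccccc9)c(OCc9ccccc9)c(-c1c(OCc9ccccc9)cc2oc(-c3ccc(OCc9ccccc9)cc3)cc(=O)c2c1OCc9ccccc9)c4)OC=C5I
F8 | step 9 | (2S)-2-Ar-4a-iodo-5,5-dimethoxy-7-(trimethylsilyloxy)-2,3,4a,5,8,8a-hexahydro-4H-chromen-4-one | O=C5C[C@@H](c4cc(OCc9ccccc9)c(OCc9ccccc9)c(-c1c(OCc9ccccc9)cc2oc(-c3ccc(OCc9ccccc9)cc3)cc(=O)c2c1OCc9ccccc9)c4)OC6CC(O[Si](C)(C)C)=CC(OC)(OC)C56I
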